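**Retrosynthetic overview**

- The target is (2S)-5,4'-dihydroxy-6,7-dimethoxy-8-prenylflavanone. The last disconnections are the 4'-O-acetyl group and the C8–prenyl bond, the latter from an 8-triflate by Stille coupling.
- Ring C is opened at O1–C8a. The route rests on this feature: on ring A the oxygen-bearing C5 and C8 are para, C6 and C7 carry methoxyls, and C8a sits ortho to the acyl-bearing C4a. Ring A is therefore a masked 2-acyl-5,6-dimethoxy-1,4-benzoquinone whose one unsubstituted carbon (C8a) is doubly activated toward the C2 hydroxyl.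
- The β-hydroxy ketone precursor comes from acylation (C4–C4a bond) of lithiated 1,2,3,4-tetramethoxybenzene with an (S)-β-silyloxy Weinreb amide. C2 is set by asymmetric hydrogenation of a β-keto ester.
- The ring B oxygen is carried as a benzyl ether up to the ketone and is then changed to an acetate. A 4-alkoxyphenyl carbinol would compete with ring A for tetravalent cerium and ionise in acid; the acetate also avoids a Lewis-acid debenzylation next to the prenyl group at the end.
- Rings A and B are bought as arenes; ring C is the only ring built (step 8).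

Key step: step 8

Assumption: in step 8 the two new ring A oxygens are taken to come from water, the methoxyl groups leaving as methanol, as is usual for oxidative demethylation by tetravalent cerium.

**Route**

Step 1
Reactants: 1 4'-benzyloxyacetophenone; 2 diethyl carbonate
Product: 3 ethyl 3-[4-(benzyloxy)phenyl]-3-oxopropanoate
Conditions: NaH, toluene, reflux; then aq. HCl
Reagents that add atoms: none
Why: Crossed Claisen condensation, in which the sodium enolate of the aryl methyl ketone is C-acylated by the non-enolisable carbonate and the product is drawn out of the equilibrium as its stabilised enolate.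

Step 2
Reactants: 3 ethyl 3-[4-(benzyloxy)phenyl]-3-oxopropanoate
Product: 4 ethyl (3S)-3-[4-(benzyloxy)phenyl]-3-hydroxypropanoate
Conditions: H2 (30 bar), [RuCl(p-cymene)((R)-BINAP)]Cl (1 mol %), EtOH, 50 °C
Reagents that add atoms: none
Why: Noyori asymmetric hydrogenation of a β-keto ester, in which the ester-chelated ketone is reduced under control of the (R)-BINAP ligand to give the (S)-benzylic alcohol (the same spatial sense as (R)-3-hydroxybutanoates, the descriptor changing because aryl outranks CH2CO2Et), the benzyl ether being inert to the homogeneous ruthenium catalyst.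

Step 3
Reactants: 4 ethyl (3S)-3-[4-(benzyloxy)phenyl]-3-hydroxypropanoate
Product: 5 ethyl (3S)-3-[4-(benzyloxy)phenyl]-3-[(tert-butyldimethylsilyl)oxy]propanoate
Conditions: TBSCl, imidazole, DMF, rt
Reagents that add atoms: tert-butyldimethylsilyl chloride, CC(C)(C)[Si](C)(C)Cl
Why: Imidazole-promoted silylation masks the secondary hydroxyl as a base-stable silyl ether for the amide formation and the aryllithium addition, without touching the stereocentre.

Step 4
Reactants: 5 ethyl (3S)-3-[4-(benzyloxy)phenyl]-3-[(tert-butyldimethylsilyl)oxy]propanoate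
Product: 6 (3S)-3-[4-(benzyloxy)phenyl]-3-[(tert-butyldimethylsilyl)oxy]-N-methoxy-N-methylpropanamide
Conditions: MeNH(OMe)·HCl, i-PrMgCl, THF, −20 → 0 °C
Reagents that add atoms: N,O-dimethylhydroxylamine hydrochloride, CNOC.Cl
Why: Direct aminolysis of the ester by the chloromagnesium amide of N,O-dimethylhydroxylamine gives the Weinreb amide at a temperature where β-elimination of the silyloxy group is not expected.

Step 5
Reactants: 7 1,2,3,4-tetramethoxybenzene; 6 (3S)-3-[4-(benzyloxy)phenyl]-3-[(tert-butyldimethylsilyl)oxy]-N-methoxy-N-methylpropanamide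
Product: 9 (3S)-3-[4-(benzyloxy)phenyl]-3-[(tert-butyldimethylsilyl)oxy]-1-(2,3,4,5-tetramethoxyphenyl)propan-1-one, via aryllithium 8 (not isolated)
Conditions: 7 (1.5 equiv), n-BuLi (1.3 equiv), TMEDA, THF, 0 °C; then 6, −78 → −20 °C; aq. NH4Cl
Reagents that add atoms: none
Why: Directed ortho-lithiation of the arene (both ring hydrogens are equivalent and ortho to a methoxyl) followed by Weinreb ketone synthesis, in which the chelated tetrahedral intermediate prevents over-addition and the excess of arene over n-BuLi leaves no butyllithium to attack the amide.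

Step 6
Reactants: 9 (3S)-3-[4-(benzyloxy)phenyl]-3-[(tert-butyldimethylsilyl)oxy]-1-(2,3,4,5-tetramethoxyphenyl)propan-1-one
Product: 11 4-[(1S)-1-[(tert-butyldimethylsilyl)oxy]-3-oxo-3-(2,3,4,5-tetramethoxyphenyl)propyl]phenyl acetate, via free phenol 10 (not isolated)
Conditions: H2 (1 atm), 10% Pd/C, EtOAc, rt; filter; then Ac2O, pyridine, 0 °C → rt
Reagents that add atoms: acetic anhydride, CC(=O)OC(C)=O
Why: Hydrogenolysis of the aryl benzyl ether and acetylation of the freed phenol exchange an electron-releasing ether for an electron-withdrawing ester, so that ring B and its carbinol should resist the oxidant of step 8, while the silyl ether and the aryl ketone should survive brief hydrogenation in ethyl acetate.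

Step 7
Reactants: 11 4-[(1S)-1-[(tert-butyldimethylsilyl)oxy]-3-oxo-3-(2,3,4,5-tetramethoxyphenyl)propyl]phenyl acetate
Product: 12 4-[(1S)-1-hydroxy-3-oxo-3-(2,3,4,5-tetramethoxyphenyl)propyl]phenyl acetate
Conditions: HF·pyridine, pyridine, THF, 0 °C → rt
Reagents that add atoms: none
Why: Buffered fluoride desilylation frees the C2 hydroxyl under non-basic conditions, so the aryl acetate stays and the β-hydroxy ketone should neither dehydrate nor undergo retro-aldol cleavage.

Step 8
Reactants: 12 4-[(1S)-1-hydroxy-3-oxo-3-(2,3,4,5-tetramethoxyphenyl)propyl]phenyl acetate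
Product: 15 4-[(2S)-5,8-dihydroxy-6,7-dimethoxy-4-oxo-3,4-dihydro-2H-chromen-2-yl]phenyl acetate, via acylquinone 13 (not isolated), via chromanetrione 14 (not isolated)
Conditions: (NH4)2Ce(NO3)6 (4.4 equiv), MeCN/H2O (4:1), −10 → 0 °C; then sat. aq. Na2S2O4, EtOAc, rt, argon
Reagents that add atoms: water, O
Why: Proposed new method: tetravalent cerium takes two electrons from the 2,5-dimethoxyaryl ketone of ring A and water replaces both methoxyls (lost as methanol) to give the 2-acyl-5,6-dimethoxy-1,4-benzoquinone 13, whose only unsubstituted carbon, the future C8a, is β to both the quinone carbonyl at C5 and the C4 ketone, so the C2 hydroxyl adds there and enolisation rearomatises ring A to the 5,8-hydroquinone; the surplus oxidant takes this on to quinone 14 and dithionite returns 15. The closest known reaction types are the oxidative demethylation of 2,5-dimethoxyaryl ketones to acylquinones and the intermolecular addition of oxygen, sulfur and carbon nucleophiles to C3 of 2-acyl-1,4-benzoquinones; their intramolecular combination to close a chromanone ring is without direct precedent. Ring C closes in a 6-endo-trig oxa-Michael mode, the tether reaching C8a when the ketone carbonyl lies s-trans to the C4a=C8a bond. No stereocentre is formed, and because the C2–O bond is never broken the S configuration from step 2 is kept. The step needs ring A to be oxidised before ring B or the carbinol, which the 4-acetoxy group secures by raising the oxidation potential of ring B and disfavouring benzylic ionisation, and it needs attack at C8a alone, which holds because every other quinone carbon is substituted. More than four equivalents of oxidant are used so that redox exchange between 15 and unreacted 13 cannot strand material as the acylhydroquinone, which can no longer cyclise.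

Step 9
Reactants: 15 4-[(2S)-5,8-dihydroxy-6,7-dimethoxy-4-oxo-3,4-dihydro-2H-chromen-2-yl]phenyl acetate
Product: 16 4-[(2S)-5-hydroxy-6,7-dimethoxy-4-oxo-8-{[(trifluoromethyl)sulfonyl]oxy}-3,4-dihydro-2H-chromen-2-yl]phenyl acetate
Conditions: Tf2O (1.05 equiv), pyridine, CH2Cl2, −78 → −30 °C, argon
Reagents that add atoms: trifluoromethanesulfonic anhydride, O=S(=O)(OS(=O)(=O)C(F)(F)F)C(F)(F)F
Why: Chemoselective O-sulfonylation, in which the 5-hydroxyl is held in a hydrogen bond to the C4 carbonyl and is far less nucleophilic, so one equivalent of anhydride at low temperature should react only at the free 8-hydroxyl, and pyridine is too weak a base to open the flavanone ring.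

Step 10
Reactants: 16 4-[(2S)-5-hydroxy-6,7-dimethoxy-4-oxo-8-{[(trifluoromethyl)sulfonyl]oxy}-3,4-dihydro-2H-chromen-2-yl]phenyl acetate; 17 tributyl(3-methylbut-2-en-1-yl)stannane
Product: 18 4-[(2S)-5-hydroxy-6,7-dimethoxy-8-(3-methylbut-2-en-1-yl)-4-oxo-3,4-dihydro-2H-chromen-2-yl]phenyl acetate
Conditions: Pd(PPh3)4 (10 mol %), LiCl, DMF, 90 °C
Reagents that add atoms: none
Why: Stille coupling of the aryl triflate under neutral conditions with zerovalent palladium, LiCl assisting oxidative addition and transmetalation; reductive elimination at the unsubstituted allyl terminus should give the linear prenyl group, and the chelated phenol, the acetate and C2 are not affected.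

Step 11
Reactants: 18 4-[(2S)-5-hydroxy-6,7-dimethoxy-8-(3-methylbut-2-en-1-yl)-4-oxo-3,4-dihydro-2H-chromen-2-yl]phenyl acetate
Product: 19 (2S)-5-hydroxy-2-(4-hydroxyphenyl)-6,7-dimethoxy-8-(3-methylbut-2-en-1-yl)-2,3-dihydro-4H-chromen-4-one
Conditions: Candida antarctica lipase B (immobilised), n-BuOH, THF, 40 °C
Reagents that add atoms: none
Why: Lipase-catalysed transesterification of the unhindered phenolic acetate to butanol runs at neutral pH, so base-induced ring opening and racemisation at C2 and acid-induced hydration of the prenyl group are both avoided.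

**Compound list**

1 | 4'-benzyloxyacetophenone | CC(=O)c1ccc(OCc2ccccc2)cc1 | starting material
2 | diethyl carbonate | CCOC(=O)OCC | starting material
3 | ethyl 3-[4-(benzyloxy)phenyl]-3-oxopropanoate | CCOC(=O)CC(=O)c1ccc(OCc2ccccc2)cc1 | intermediate
4 | ethyl (3S)-3-[4-(benzyloxy)phenyl]-3-hydroxypropanoate | CCOC(=O)C[C@H](O)c1ccc(OCc2ccccc2)cc1 | intermediate
5 | ethyl (3S)-3-[4-(benzyloxy)phenyl]-3-[(tert-butyldimethylsilyl)oxy]propanoate | CCOC(=O)C[C@H](O[Si](C)(C)C(C)(C)C)c1ccc(OCc2ccccc2)cc1 | intermediate
6 | (3S)-3-[4-(benzyloxy)phenyl]-3-[(tert-butyldimethylsilyl)oxy]-N-methoxy-N-methylpropanamide | CON(C)C(=O)C[C@H](O[Si](C)(C)C(C)(C)C)c1ccc(OCc2ccccc2)cc1 | intermediate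
7 | 1,2,3,4-tetramethoxybenzene | COc1ccc(OC)c(OC)c1OC | starting material
8 | (2,3,4,5-tetramethoxyphenyl)lithium | [Li]c1cc(OC)c(OC)c(OC)c1OC | intermediate
9 | (3S)-3-[4-(benzyloxy)phenyl]-3-[(tert-butyldimethylsilyl)oxy]-1-(2,3,4,5-tetramethoxyphenyl)propan-1-one | COc1cc(C(=O)C[C@H](O[Si](C)(C)C(C)(C)C)c2ccc(OCc3ccccc3)cc2)c(OC)c(OC)c1OC | intermediate
10 | (3S)-3-[(tert-butyldimethylsilyl)oxy]-3-(4-hydroxyphenyl)-1-(2,3,4,5-tetramethoxyphenyl)propan-1-one | COc1cc(C(=O)C[C@H](O[Si](C)(C)C(C)(C)C)c2ccc(O)cc2)c(OC)c(OC)c1OC | intermediate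
11 | 4-[(1S)-1-[(tert-butyldimethylsilyl)oxy]-3-oxo-3-(2,3,4,5-tetramethoxyphenyl)propyl]phenyl acetate | COc1cc(C(=O)C[C@H](O[Si](C)(C)C(C)(C)C)c2ccc(OC(C)=O)cc2)c(OC)c(OC)c1OC | intermediate
12 | 4-[(1S)-1-hydroxy-3-oxo-3-(2,3,4,5-tetramethoxyphenyl)propyl]phenyl acetate | COc1cc(C(=O)C[C@H](O)c2ccc(OC(C)=O)cc2)c(OC)c(OC)c1OC | intermediate
13 | 4-[(1S)-3-(4,5-dimethoxy-3,6-dioxocyclohexa-1,4-dien-1-yl)-1-hydroxy-3-oxopropyl]phenyl acetate | COC1=C(OC)C(=O)C(C(=O)C[C@H](O)c2ccc(OC(C)=O)cc2)=CC1=O | intermediate
14 | 4-[(2S)-6,7-dimethoxy-4,5,8-trioxo-3,4,5,8-tetrahydro-2H-chromen-2-yl]phenyl acetate | COC1=C(OC)C(=O)C2=C(C1=O)C(=O)C[C@@H](c1ccc(OC(C)=O)cc1)O2 | intermediate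
15 | 4-[(2S)-5,8-dihydroxy-6,7-dimethoxy-4-oxo-3,4-dihydro-2H-chromen-2-yl]phenyl acetate | COc1c(O)c2c(c(O)c1OC)O[C@H](c1ccc(OC(C)=O)cc1)CC2=O | intermediate
16 | 4-[(2S)-5-hydroxy-6,7-dimethoxy-4-oxo-8-{[(trifluoromethyl)sulfonyl]oxy}-3,4-dihydro-2H-chromen-2-yl]phenyl acetate | COc1c(O)c2c(c(OS(=O)(=O)C(F)(F)F)c1OC)O[C@H](c1ccc(OC(C)=O)cc1)CC2=O | intermediate
17 | tributyl(3-methylbut-2-en-1-yl)stannane | CCCC[Sn](CCCC)(CCCC)CC=C(C)C | starting material
18 | 4-[(2S)-5-hydroxy-6,7-dimethoxy-8-(3-methylbut-2-en-1-yl)-4-oxo-3,4-dihydro-2H-chromen-2-yl]phenyl acetate | COc1c(O)c2c(c(CC=C(C)C)c1OC)O[C@H](c1ccc(OC(C)=O)cc1)CC2=O | intermediate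
19 | (2S)-5-hydroxy-2-(4-hydroxyphenyl)-6,7-dimethoxy-8-(3-methylbut-2-en-1-yl)-2,3-dihydro-4H-chromen-4-one | COc1c(O)c2c(c(CC=C(C)C)c1OC)O[C@H](c1ccc(O)cc1)CC2=O | target

**Step count**

Total steps: 11. Longest linear sequence: 11 steps (1 → 19). Compounds 7 and 17 enter at steps 5 and 10.

**Steps most likely to fail**

1. Step 8. The tethered hydroxyl may be outrun by water in adding to the acylquinone. The β-hydroxy ketone may dehydrate in the acidic oxidising medium. The over-oxidised trione may also open by β-elimination before it is reduced, which would erode the configuration at C2.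
 The fallback builds ring C by a classical chromone closure and sets C2 by catalyst control. It sets out from aryllithium 8 (made from 7 as in step 5) and comes back at quinone 14, which is reduced to 15 with dithionite as in step 8. Quenching 8 with B(OMe)3 gives dimethyl (2,3,4,5-tetramethoxyphenyl)boronate F1, which alkaline H2O2 oxidises in the same flask to 2,3,4,5-tetramethoxyphenol F2. Acetylation at its only free ring position with AcOH and BF3·OEt2 gives 1-(2-hydroxy-3,4,5,6-tetramethoxyphenyl)ethanone F3. Condensation with Me2NCH(OMe)2 gives (E)-3-(dimethylamino)-1-(2-hydroxy-3,4,5,6-tetramethoxyphenyl)prop-2-en-1-one F4, which aqueous HCl closes to 5,6,7,8-tetramethoxy-4H-chromen-4-one F5. Asymmetric conjugate addition of 4-acetoxyphenylboronic acid with Pd(OCOCF3)2 and the enantiomer of the tert-butyl pyridine-oxazoline ligand that leads to the 2S product gives 4-[(2S)-5,6,7,8-tetramethoxy-4-oxo-3,4-dihydro-2H-chromen-2-yl]phenyl acetate F6. Oxidative demethylation of its para 5,8-dimethoxy pair with (NH4)2Ce(NO3)6 gives 14.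

2. Step 10. Oxidative addition into the doubly ortho-substituted, electron-rich triflate may be slow. Allylic transposition during transmetalation and reductive elimination may deliver the 1,1-dimethylallyl isomer.
 The fallback removes the regiochemical question by coupling an unsubstituted allyl group and then building the trisubstituted alkene by metathesis. It sets out from 16 and comes back at 18. Stille coupling of 16 with allyltributylstannane (Pd(PPh3)4, LiCl, DMF) gives 4-[(2S)-5-hydroxy-6,7-dimethoxy-4-oxo-8-(prop-2-en-1-yl)-3,4-dihydro-2H-chromen-2-yl]phenyl acetate F7. Cross-metathesis with excess 2-methylbut-2-ene and the second-generation Grubbs catalyst in CH2Cl2 at 40 °C converts F7 into 18.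

3. Step 9. Site selectivity between the two hydroxyls may be lost, and the hydroquinone may be oxidised by air in the presence of base.
 The fallback blocks the 5-hydroxyl covalently before sulfonylation. It sets out from 15 and comes back at 16. Treatment of 15 with BF3·OEt2 in CH2Cl2 gives the 5-O,4-O-difluoroboron chelate of 15 F8, in which the 5-oxygen and the C4 carbonyl are tied up and the ring is less easily oxidised. Tf2O and pyridine then give the 5-O,4-O-difluoroboron chelate of 16 F9. Warming F9 in MeOH releases 16.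

**Further compounds**

F1 | step 8 | dimethyl (2,3,4,5-tetramethoxyphenyl)boronate | COB(OC)c1cc(OC)c(OC)c(OC)c1OC
F2 | step 8 | 2,3,4,5-tetramethoxyphenol | COc1cc(O)c(OC)c(OC)c1OC
F3 | step 8 | 1-(2-hydroxy-3,4,5,6-tetramethoxyphenyl)ethanone | CC(=O)c1c(O)c(OC)c(OC)c(OC)c1OC
F4 | step 8 | (E)-3-(dimethylamino)-1-(2-hydroxy-3,4,5,6-tetramethoxyphenyl)prop-2-en-1-one | CN(C)/C=C/C(=O)c1c(O)c(OC)c(OC)c(OC)c1OC
F5 | step 8 | 5,6,7,8-tetramethoxy-4H-chromen-4-one | O=c1ccoc2c(OC)c(OC)c(OC)c(OC)c12
F6 | step 8 | 4-[(2S)-5,6,7,8-tetramethoxy-4-oxo-3,4-dihydro-2H-chromen-2-yl]phenyl acetate | COc1c(OC)c2c(c(OC)c1OC)O[C@H](c1ccc(OC(C)=O)cc1)CC2=O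
F7 | step 10 | 4-[(2S)-5-hydroxy-6,7-dimethoxy-4-oxo-8-(prop-2-en-1-yl)-3,4-dihydro-2H-chromen-2-yl]phenyl acetate | COc1c(O)c2c(c(CC=C)c1OC)O[C@H](c1ccc(OC(C)=O)cc1)CC2=O
F8 | step 9 | 5-O,4-O-difluoroboron chelate of 15 | COc1c(OC)c(O)c2O[C@H](c3ccc(OC(C)=O)cc3)CC3=[O+][B-](F)(F)Oc1c23
F9 | step 9 | 5-O,4-O-difluoroboron chelate of 16 | COc1c(OC)c(OS(=O)(=O)C(F)(F)F)c2O[C@H](c3ccc(OC(C)=O)cc3)CC3=[O+][B-](F)(F)Oc1c23
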